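**Retrosynthetic overview**

- Marchantin H is opened last at its three O-methyl groups and at the ring B–ring C CH2–CH2 bridge (intramolecular Wittig reaction, then hydrogenation). Before that it is opened at the ring C–ring D diaryl ether (copper-catalysed coupling with 2-bromo-3,4-dimethoxybenzaldehyde).
- The strategy rests on ring B: a 1,4-disubstituted benzene whose only substituents are the ring A ether oxygen and, para to it, the benzylic bridge carbon. Ring B is built from C3–C6 of methyl coumalate (the ester carbon on C5 becomes the bridge carbon) and the two carbons of an ethynyl ether on the ring A oxygen, with loss of CO2.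
- The ethynyl ether comes from the ring A phenol (trichloroethylene, then n-BuLi). The ring A–ring D bibenzyl comes from isovanillin and a 3-benzyloxybenzyl ylide (Wittig, then diimide).
- Order of ring formation: rings A, C and D are bought; ring B is made in step 7; the 18-membered macrocycle is closed in step 13.

Key step: step 7

Remark on the chemistry: the target has no stereocentre; the alkenes 6 and 25 are carried on as E/Z mixtures because both are hydrogenated.

**Step 1**
Reactants: 1 3-benzyloxybenzyl alcohol
Product: 2 3-benzyloxybenzyl bromide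
Conditions: PBr3, CH2Cl2, 0 °C
Reagents that add atoms: phosphorus tribromide, BrP(Br)Br
Why: Bromide displaces the activated phosphite ester of a primary benzylic alcohol (SN2), and the benzyl aryl ether is inert at 0 °C.

**Step 2**
Reactants: 2 3-benzyloxybenzyl bromide
Product: 3 (3-benzyloxybenzyl)triphenylphosphonium bromide
Conditions: PPh3, toluene, reflux
Reagents that add atoms: triphenylphosphine, c1ccc(cc1)P(c1ccccc1)c1ccccc1
Why: SN2 quaternisation of triphenylphosphine by a benzylic bromide should give the salt, which precipitates from toluene.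

**Step 3**
Reactants: 3 (3-benzyloxybenzyl)triphenylphosphonium bromide; 4 isovanillin (3-hydroxy-4-methoxybenzaldehyde)
Product: 6 5-[2-(3-benzyloxyphenyl)ethenyl]-2-methoxyphenol (E/Z mixture), via phosphonium ylide 5 (not isolated)
Conditions: KOtBu (2.2 equiv), THF, 0 °C to rt; then 1 M HCl
Reagents that add atoms: none
Why: Wittig olefination with a semi-stabilised benzylide should proceed on the unprotected aldehyde, because the phenoxide oxygen of isovanillin is meta to the formyl group and cannot deactivate it by resonance; the second equivalent of base covers the phenol.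

**Step 4**
Reactants: 6 5-[2-(3-benzyloxyphenyl)ethenyl]-2-methoxyphenol
Product: 7 5-[2-(3-benzyloxyphenyl)ethyl]-2-methoxyphenol
Conditions: TsNHNH2 (excess, in portions), NaOAc, DME/H2O, reflux
Reagents that add atoms: none
Why: Diimide generated from tosylhydrazide transfers H2 concertedly to the non-polar stilbene C=C and does not hydrogenolyse the benzyl ether, which catalytic hydrogenation over palladium would remove.

**Step 5**
Reactants: 7 5-[2-(3-benzyloxyphenyl)ethyl]-2-methoxyphenol; 8 trichloroethylene
Product: 10 4-[2-(3-benzyloxyphenyl)ethyl]-2-[(E)-1,2-dichloroethenyloxy]-1-methoxybenzene, via dichloroacetylene 9 (not isolated)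
Conditions: K2CO3, DMF, 70 °C
Reagents that add atoms: none
Why: Base dehydrochlorinates trichloroethylene to dichloroacetylene, to which the phenoxide adds in trans fashion, the known O-dichlorovinylation of phenols that gives the (E)-1,2-dichlorovinyl ether.

**Step 6**
Reactants: 10 4-[2-(3-benzyloxyphenyl)ethyl]-2-[(E)-1,2-dichloroethenyloxy]-1-methoxybenzene
Product: 13 4-[2-(3-benzyloxyphenyl)ethyl]-2-ethynyloxy-1-methoxybenzene, via chloroethynyl ether 11 (not isolated), via lithium acetylide 12 (not isolated)
Conditions: n-BuLi (2.5 equiv), Et2O, −78 to −40 °C; then H2O, −78 °C; rapid filtration through basic alumina, used at once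
Reagents that add atoms: none
Why: Vinylic deprotonation and elimination of LiCl give the chloroalkynyl ether, lithium–chlorine exchange gives the lithium acetylide and protonation gives the terminal ynol ether (the dichlorovinyl ether route to alkynyl ethers); at −78 °C the benzyl and methyl ethers should not be metalated.

**Step 7**
Reactants: 13 4-[2-(3-benzyloxyphenyl)ethyl]-2-ethynyloxy-1-methoxybenzene; 14 methyl coumalate (methyl 2-oxo-2H-pyran-5-carboxylate)
Product: 16 methyl 4-{5-[2-(3-benzyloxyphenyl)ethyl]-2-methoxyphenoxy}benzoate, via bridged bicyclic lactone 15 (not isolated)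
Conditions: 14 (1.5 equiv), toluene, 120 °C, sealed tube
Reagents that add atoms: none
Why: The electron-poor 2-pyrone 14 is the 4π partner and the electron-rich ynol ether 13 the 2π partner of an inverse-electron-demand Diels–Alder reaction; the closest known type is the benzannulation of coumalates and other 2-pyrones with ynamines, ynol ethers and ketene acetals. The donor-polarised terminal alkyne carbon bonds to pyrone C6, the terminus conjugated to both carbonyl groups, and the oxygen-bearing carbon bonds to C3, giving the 2-oxabicyclo[2.2.2]octadienone 15, which ejects CO2 by a retro-(4+2) reaction and is aromatic at once. Ring B is thus closed by an intermolecular (4+2) cycloaddition that forms both new C–C bonds, followed by cycloreversion. No stereocentre remains, because the two bridgehead centres of 15 are lost on aromatisation. The selectivity needed is regiochemical, aryloxy para and not meta to the ester, and it is secured by the matched polarity of the ynol ether β-carbon and C6 of the 5-ester-substituted pyrone. Nothing else in 13 is a comparably reactive π-donor, so the benzyl ether, methyl ether and bibenzyl should be spectators.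

**Step 8**
Reactants: 16 methyl 4-{5-[2-(3-benzyloxyphenyl)ethyl]-2-methoxyphenoxy}benzoate
Product: 17 methyl 4-{5-[2-(3-hydroxyphenyl)ethyl]-2-methoxyphenoxy}benzoate
Conditions: H2 (1 atm), 10% Pd/C, EtOAc/MeOH, rt
Reagents that add atoms: none
Why: Hydrogenolysis of the benzyl aryl ether should free the ring D phenol while the ester, diaryl ether and methyl ether are inert.

**Step 9**
Reactants: 17 methyl 4-{5-[2-(3-hydroxyphenyl)ethyl]-2-methoxyphenoxy}benzoate; 18 2-bromo-3,4-dimethoxybenzaldehyde
Product: 19 methyl 4-(5-{2-[3-(6-formyl-2,3-dimethoxyphenoxy)phenyl]ethyl}-2-methoxyphenoxy)benzoate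
Conditions: CuI (10 mol%), picolinic acid (20 mol%), K3PO4, DMSO, 90 °C
Reagents that add atoms: none
Why: Ullmann-type copper-catalysed O-arylation of a phenol with an aryl bromide that the ortho formyl group activates, under conditions suited to hindered diaryl ethers; the anhydrous phosphate base should spare the methyl ester.

**Step 10**
Reactants: 19 methyl 4-(5-{2-[3-(6-formyl-2,3-dimethoxyphenoxy)phenyl]ethyl}-2-methoxyphenoxy)benzoate
Product: 20 methyl 4-[5-(2-{3-[6-(1,3-dioxolan-2-yl)-2,3-dimethoxyphenoxy]phenyl}ethyl)-2-methoxyphenoxy]benzoate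
Conditions: ethylene glycol, p-TsOH·H2O (cat.), benzene, reflux, Dean–Stark
Reagents that add atoms: ethylene glycol, OCCO
Why: Acid-catalysed acetalisation with azeotropic removal of water masks the aldehyde for the hydride reduction, and any ester exchanged with the glycol would converge on the same alcohol in step 11.

**Step 11**
Reactants: 20 methyl 4-[5-(2-{3-[6-(1,3-dioxolan-2-yl)-2,3-dimethoxyphenoxy]phenyl}ethyl)-2-methoxyphenoxy]benzoate
Product: 21 {4-[5-(2-{3-[6-(1,3-dioxolan-2-yl)-2,3-dimethoxyphenoxy]phenyl}ethyl)-2-methoxyphenoxy]phenyl}methanol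
Conditions: LiAlH4, THF, 0 °C; then H2O, aq. NaOH
Reagents that add atoms: none
Why: Hydride reduction of the benzoate should give the primary benzylic alcohol, and the dioxolane and the ethers are inert to LiAlH4 and to the basic work-up.

**Step 12**
Reactants: 21 {4-[5-(2-{3-[6-(1,3-dioxolan-2-yl)-2,3-dimethoxyphenoxy]phenyl}ethyl)-2-methoxyphenoxy]phenyl}methanol
Product: 23 [4-(5-{2-[3-(6-formyl-2,3-dimethoxyphenoxy)phenyl]ethyl}-2-methoxyphenoxy)benzyl]triphenylphosphonium bromide, via dioxolane phosphonium bromide 22 (not isolated)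
Conditions: PPh3·HBr, MeCN, reflux; then 1 M HCl, THF, rt
Reagents that add atoms: triphenylphosphine hydrobromide, [Br-].c1ccc(cc1)[PH+](c1ccccc1)c1ccccc1; water, O
Why: Triphenylphosphine hydrobromide converts the electron-rich 4-aryloxybenzylic alcohol by way of the benzylic bromide into the phosphonium salt (the one-pot preparation of benzylphosphonium salts from benzylic alcohols), and the aqueous acid then hydrolyses the dioxolane to the aldehyde.

**Step 13**
Reactants: 23 [4-(5-{2-[3-(6-formyl-2,3-dimethoxyphenoxy)phenyl]ethyl}-2-methoxyphenoxy)benzyl]triphenylphosphonium bromide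
Product: 25 macrocyclic stilbene (tri-O-methylmarchantin H with a CH=CH bridge between rings B and C; E/Z mixture), via aldehyde ylide 24 (not isolated)
Conditions: NaOMe, CH2Cl2, rt, slow addition of 23 (high dilution)
Reagents that add atoms: none
Why: Intramolecular Wittig olefination under high dilution should close the 18-membered ring at the ring B–ring C bridge, the established way of closing macrocyclic bis(bibenzyl) skeletons; the alkene geometry is immaterial.

**Step 14**
Reactants: 25 macrocyclic stilbene
Product: 26 tri-O-methylmarchantin H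
Conditions: H2 (1 atm), 10% Pd/C, EtOAc, rt
Reagents that add atoms: none
Why: Heterogeneous catalytic hydrogenation saturates both stilbene isomers to the bibenzyl bridge, and no hydrogenolysable group remains.

**Step 15**
Reactants: 26 tri-O-methylmarchantin H
Product: 27 marchantin H
Conditions: BBr3, CH2Cl2, −78 °C to rt; then H2O
Reagents that add atoms: none
Why: Lewis-acid cleavage of the three aryl methyl ethers by BBr3 (bromide attack at methyl) should free the phenol and the catechol, while the two diaryl ether bonds resist cleavage.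

**Compound list**

1 | 3-benzyloxybenzyl alcohol | OCc1cccc(OCc2ccccc2)c1 | starting material
2 | 3-benzyloxybenzyl bromide | BrCc1cccc(OCc2ccccc2)c1 | intermediate
3 | (3-benzyloxybenzyl)triphenylphosphonium bromide | [Br-].c1ccc(cc1)[P+](Cc1cccc(OCc2ccccc2)c1)(c1ccccc1)c1ccccc1 | intermediate
4 | isovanillin | COc1ccc(C=O)cc1O | starting material
5 | (3-benzyloxybenzylidene)triphenylphosphorane (not isolated) | c1ccc(cc1)P(=Cc1cccc(OCc2ccccc2)c1)(c1ccccc1)c1ccccc1 | intermediate
6 | 5-[2-(3-benzyloxyphenyl)ethenyl]-2-methoxyphenol (E/Z mixture, geometry not defined) | COc1ccc(C=Cc2cccc(OCc3ccccc3)c2)cc1O | intermediate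
7 | 5-[2-(3-benzyloxyphenyl)ethyl]-2-methoxyphenol | COc1ccc(CCc2cccc(OCc3ccccc3)c2)cc1O | intermediate
8 | trichloroethylene | ClC=C(Cl)Cl | starting material
9 | dichloroacetylene (not isolated) | ClC#CCl | intermediate
10 | 4-[2-(3-benzyloxyphenyl)ethyl]-2-[(E)-1,2-dichloroethenyloxy]-1-methoxybenzene | COc1ccc(CCc2cccc(OCc3ccccc3)c2)cc1O/C(Cl)=C\Cl | intermediate
11 | 4-[2-(3-benzyloxyphenyl)ethyl]-2-(chloroethynyloxy)-1-methoxybenzene (not isolated) | COc1ccc(CCc2cccc(OCc3ccccc3)c2)cc1OC#CCl | intermediate
12 | lithium acetylide of 13 (not isolated) | [Li]C#COc1cc(CCc2cccc(OCc3ccccc3)c2)ccc1OC | intermediate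
13 | 4-[2-(3-benzyloxyphenyl)ethyl]-2-ethynyloxy-1-methoxybenzene | C#COc1cc(CCc2cccc(OCc3ccccc3)c2)ccc1OC | intermediate
14 | methyl coumalate | COC(=O)C1=COC(=O)C=C1 | starting material
15 | methyl 8-aryloxy-3-oxo-2-oxabicyclo[2.2.2]octa-5,7-diene-6-carboxylate, aryl = 5-[2-(3-benzyloxyphenyl)ethyl]-2-methoxyphenyl (racemic, bridgehead configuration fixed by the bicycle; not isolated) | O=C1OC2C=C(Oc3cc(CCc4cccc(OCc5ccccc5)c4)ccc3OC)C1C=C2C(=O)OC | intermediate
16 | methyl 4-{5-[2-(3-benzyloxyphenyl)ethyl]-2-methoxyphenoxy}benzoate | COC(=O)c1ccc(Oc2cc(CCc3cccc(OCc4ccccc4)c3)ccc2OC)cc1 | intermediate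
17 | methyl 4-{5-[2-(3-hydroxyphenyl)ethyl]-2-methoxyphenoxy}benzoate | COC(=O)c1ccc(Oc2cc(CCc3cccc(O)c3)ccc2OC)cc1 | intermediate
18 | 2-bromo-3,4-dimethoxybenzaldehyde | COc1ccc(C=O)c(Br)c1OC | starting material
19 | methyl 4-(5-{2-[3-(6-formyl-2,3-dimethoxyphenoxy)phenyl]ethyl}-2-methoxyphenoxy)benzoate | COC(=O)c1ccc(Oc2cc(CCc3cccc(Oc4c(C=O)ccc(OC)c4OC)c3)ccc2OC)cc1 | intermediate
20 | methyl 4-[5-(2-{3-[6-(1,3-dioxolan-2-yl)-2,3-dimethoxyphenoxy]phenyl}ethyl)-2-methoxyphenoxy]benzoate | COC(=O)c1ccc(Oc2cc(CCc3cccc(Oc4c(C5OCCO5)ccc(OC)c4OC)c3)ccc2OC)cc1 | intermediate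
21 | {4-[5-(2-{3-[6-(1,3-dioxolan-2-yl)-2,3-dimethoxyphenoxy]phenyl}ethyl)-2-methoxyphenoxy]phenyl}methanol | OCc1ccc(Oc2cc(CCc3cccc(Oc4c(C5OCCO5)ccc(OC)c4OC)c3)ccc2OC)cc1 | intermediate
22 | dioxolane-protected phosphonium bromide (not isolated) | [Br-].COc1ccc(CCc2cccc(Oc3c(C4OCCO4)ccc(OC)c3OC)c2)cc1Oc1ccc(C[P+](c2ccccc2)(c2ccccc2)c2ccccc2)cc1 | intermediate
23 | [4-(5-{2-[3-(6-formyl-2,3-dimethoxyphenoxy)phenyl]ethyl}-2-methoxyphenoxy)benzyl]triphenylphosphonium bromide | [Br-].COc1ccc(CCc2cccc(Oc3c(C=O)ccc(OC)c3OC)c2)cc1Oc1ccc(C[P+](c2ccccc2)(c2ccccc2)c2ccccc2)cc1 | intermediate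
24 | ylide of 23 (not isolated) | COc1ccc(CCc2cccc(Oc3c(C=O)ccc(OC)c3OC)c2)cc1Oc1ccc(C=P(c2ccccc2)(c2ccccc2)c2ccccc2)cc1 | intermediate
25 | macrocyclic stilbene, tri-O-methylmarchantin H with CH=CH between rings B and C (E/Z mixture, geometry not defined) | COc1ccc2cc1Oc1ccc(cc1)C=Cc1ccc(OC)c(OC)c1Oc1cccc(c1)CC2 | intermediate
26 | tri-O-methylmarchantin H | COc1ccc2cc1Oc1ccc(cc1)CCc1ccc(OC)c(OC)c1Oc1cccc(c1)CC2 | intermediate
27 | marchantin H | Oc1ccc2cc1Oc1ccc(cc1)CCc1ccc(O)c(O)c1Oc1cccc(c1)CC2 | target

**Step count and risks**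

Total step count: 15. Longest linear sequence: 15 steps (1 to 27); compounds 4, 8, 14 and 18 enter as purchased materials.

Steps most likely to fail:

1. Step 7 (ring B by pyrone cycloaddition). The aryloxyalkyne is a weaker donor than an alkoxy- or aminoalkyne, so the cycloaddition may be slow enough for thermal oligomerisation or hydration of the ynol ether and self-condensation of the pyrone to compete. Some regiochemical leakage to the meta-aryloxybenzoate is also possible. Fallback: the ring A–ring B ether is made by conventional aryl–oxygen bond formation instead of building ring B. Setting out from phenol 7, nucleophilic aromatic substitution on methyl 4-fluorobenzoate (Cs2CO3, DMSO, 110 °C) should give benzoate 16 directly, where the route is rejoined at step 8. This fallback makes no new compound (F0).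

2. Step 6 (ynol ether formation). Excess n-BuLi may add to the chloroalkyne or displace the aryloxide, ring A may be lithiated, or the terminal ynol ether may be lost by hydration to the aryl acetate during work-up. Fallback: the alkyne is made by bromination and double dehydrobromination of a vinyl ether instead of by the dichlorovinyl ether route. Setting out from phenol 7, iridium-catalysed vinyl transfer from vinyl acetate ([Ir(cod)Cl]2, Na2CO3, toluene, 100 °C) should give 4-[2-(3-benzyloxyphenyl)ethyl]-2-ethenyloxy-1-methoxybenzene F1. Addition of one equivalent of Br2 (CH2Cl2, −78 °C) should give 4-[2-(3-benzyloxyphenyl)ethyl]-2-(1,2-dibromoethoxy)-1-methoxybenzene F2. NaNH2 in liquid NH3/THF should eliminate HBr twice, through 4-[2-(3-benzyloxyphenyl)ethyl]-2-(2-bromoethenyloxy)-1-methoxybenzene F3, and after quenching the route is rejoined at ethynyl ether 13.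

3. Step 13 (macrocyclisation). Intermolecular olefination may outrun ring closure, so that dimers and oligomers form instead of the strained 18-membered cyclophane. Fallback: the same bridge is closed by reductive carbonyl coupling on a low-valent titanium surface instead of by an ylide. Setting out from ester aldehyde 19, LiAlH4 (THF, 0 °C) should give {4-[5-(2-{3-[6-(hydroxymethyl)-2,3-dimethoxyphenoxy]phenyl}ethyl)-2-methoxyphenoxy]phenyl}methanol F4. MnO2 (CH2Cl2, rt) should oxidise both benzylic alcohols to 2-(3-{2-[3-(4-formylphenoxy)-4-methoxyphenyl]ethyl}phenoxy)-3,4-dimethoxybenzaldehyde F5. Intramolecular McMurry coupling (TiCl4, Zn, pyridine, THF, reflux, slow addition) should give macrocyclic stilbene 25, where the route is rejoined at step 14.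

**Further compounds**

F0 | step 7 | none | none
F1 | step 6 | 4-[2-(3-benzyloxyphenyl)ethyl]-2-ethenyloxy-1-methoxybenzene | C=COc1cc(CCc2cccc(OCc3ccccc3)c2)ccc1OC
F2 | step 6 | 4-[2-(3-benzyloxyphenyl)ethyl]-2-(1,2-dibromoethoxy)-1-methoxybenzene (racemic) | BrCC(Br)Oc1cc(CCc2cccc(OCc3ccccc3)c2)ccc1OC
F3 | step 6 | 4-[2-(3-benzyloxyphenyl)ethyl]-2-(2-bromoethenyloxy)-1-methoxybenzene (E/Z mixture) | BrC=COc1cc(CCc2cccc(OCc3ccccc3)c2)ccc1OC
F4 | step 13 | {4-[5-(2-{3-[6-(hydroxymethyl)-2,3-dimethoxyphenoxy]phenyl}ethyl)-2-methoxyphenoxy]phenyl}methanol | OCc1ccc(Oc2cc(CCc3cccc(Oc4c(CO)ccc(OC)c4OC)c3)ccc2OC)cc1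
F5 | step 13 | 2-(3-{2-[3-(4-formylphenoxy)-4-methoxyphenyl]ethyl}phenoxy)-3,4-dimethoxybenzaldehyde | O=Cc1ccc(Oc2cc(CCc3cccc(Oc4c(C=O)ccc(OC)c4OC)c3)ccc2OC)cc1
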